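**Retrosynthetic overview**

1. Target 23 comes from protected flavanone 22 by one hydrogenolysis that removes two benzyl ethers and one benzyl carbonate.
2. Ring C of 22 is closed last by intramolecular Friedel–Crafts acylation (bond C4–C4a) of the (S)-3-aryloxy-3-arylpropanoic acid 20. The route rests on one feature of ring A: the piperidine-bearing carbon C6 is para to C8a, the carbon that carries O1. In the open aryl ether the two carbons ortho to the ether oxygen (future C4a and C8) are therefore homotopic, and acylation at either gives the same 6-substituted flavanone.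
3. Acid 20 comes from a Mitsunobu inversion (bond O1–C2) between the symmetric phenol 11 and the (R)-β-hydroxy tert-butyl ester 18, followed by acidolysis of the ester. Alcohol 18 comes from asymmetric hydrogenation of β-keto ester 17.
4. Phenol 11 comes from 4-bromo-2,6-difluorobenzaldehyde: double SNAr with benzyl alcohol, addition of a 4-chlorobutyl Grignard reagent to the (S)-tert-butanesulfinyl imine (sets the piperidine carbon as R), ring closure by N-alkylation, N-methylation, and palladium-catalysed hydroxylation of the aryl bromide.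
5. Ring order: rings A and B are bought in, the piperidine ring is closed in step 4, and ring C is closed in step 13.

Key step: step 13

Assumption: compounds 1, 3, 5, 12 and 14 are taken as commercial. The acid is carried as a tert-butyl ester because an ethyl ester could not be saponified beside the aryl benzyl carbonate, and the para-oxygen of ring A is carried as an aryl bromide because selective protection of a phloroglucinol aldehyde is not reliable.

**Route**

Step 1
Reactants: 1 4-bromo-2,6-difluorobenzaldehyde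
Product: 2 2,6-bis(benzyloxy)-4-bromobenzaldehyde
Conditions: BnOH (2.4 equiv), NaH (2.4 equiv), THF, 0 °C; then 1, 0 → 50 °C
Reagents that add atoms: benzyl alcohol, OCc1ccccc1
Why: Nucleophilic aromatic substitution (SNAr): both fluorides are ortho to the formyl group and should be displaced by benzyloxide through Meisenheimer intermediates, while the bromide, a poorer SNAr leaving group, stays as the masked para-phenol, so the symmetric pattern is fixed without a regiochemical choice.

Step 2
Reactants: 2 2,6-bis(benzyloxy)-4-bromobenzaldehyde; 3 (S)-tert-butanesulfinamide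
Product: 4 (S,E)-N-[2,6-bis(benzyloxy)-4-bromobenzylidene]-2-methylpropane-2-sulfinamide
Conditions: Ti(OEt)4 (2 equiv), THF, 65 °C
Reagents that add atoms: none
Why: Ti(OEt)4-mediated condensation of an aldehyde with a sulfinamide (sulfinyl imine formation), in which the titanium alkoxide activates the hindered aldehyde and takes up the water; the sulfur stereocentre is untouched and the E aldimine is expected.

Step 3
Reactants: 4 (S,E)-N-[2,6-bis(benzyloxy)-4-bromobenzylidene]-2-methylpropane-2-sulfinamide; 5 1-bromo-4-chlorobutane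
Product: 7 (S)-N-{(1R)-1-[2,6-bis(benzyloxy)-4-bromophenyl]-5-chloropentyl}-2-methylpropane-2-sulfinamide, via 4-chlorobutylmagnesium bromide 6 (not isolated)
Conditions: 5, Mg, Et2O, rt; add to 4, CH2Cl2, −48 °C → rt; aq NH4Cl
Reagents that add atoms: none
Why: Grignard 1,2-addition to an N-tert-butanesulfinyl aldimine in a non-coordinating solvent: magnesium is held by the sulfinyl oxygen in a six-membered chair transition state with tert-butyl equatorial, so the alkyl group should be delivered to the Re face of the (S)-sulfinyl imine and set the new carbon as R; magnesium inserts selectively into the C–Br bond of 5 and the aryl bromide is inert at low temperature.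

Step 4
Reactants: 7 (S)-N-{(1R)-1-[2,6-bis(benzyloxy)-4-bromophenyl]-5-chloropentyl}-2-methylpropane-2-sulfinamide
Product: 9 (2R)-2-[2,6-bis(benzyloxy)-4-bromophenyl]piperidine, via amino chloride hydrochloride 8 (not isolated)
Conditions: HCl (4 M in dioxane), MeOH, 0 °C → rt; evaporate; K2CO3, NaI (cat.), MeCN, 70 °C
Reagents that add atoms: none
Why: Methanolic HCl cleaves the N–S bond, and the freed primary amine then displaces the primary chloride in a Finkelstein-assisted 6-exo-tet N-alkylation that closes the piperidine ring; the stereocentre takes no part and the benzyl ethers are stable to both stages.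

Step 5
Reactants: 9 (2R)-2-[2,6-bis(benzyloxy)-4-bromophenyl]piperidine
Product: 10 (2R)-2-[2,6-bis(benzyloxy)-4-bromophenyl]-1-methylpiperidine
Conditions: 37% aq HCHO, NaBH(OAc)3, ClCH2CH2Cl, rt
Reagents that add atoms: formaldehyde, C=O
Why: Reductive amination: the secondary amine and formaldehyde give an iminium ion that the acetoxyborohydride reduces, so mono-methylation without quaternisation is expected and the aryl bromide and benzyl ethers are inert.

Step 6
Reactants: 10 (2R)-2-[2,6-bis(benzyloxy)-4-bromophenyl]-1-methylpiperidine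
Product: 11 3,5-bis(benzyloxy)-4-[(2R)-1-methylpiperidin-2-yl]phenol
Conditions: Pd2(dba)3 (2 mol%), tBuXPhos (8 mol%), KOH (3 equiv), 1,4-dioxane/H2O, 100 °C; then aq NH4Cl to pH 8
Reagents that add atoms: potassium hydroxide, [K+].[OH-]
Why: Palladium-catalysed hydroxylation of an aryl bromide (oxidative addition to zerovalent palladium, bromide–hydroxide exchange, and C–O reductive elimination promoted by the bulky biarylphosphine); the bromide is unhindered, and benzyl ethers, the tertiary amine and the non-acidic benzylic stereocentre tolerate hot aqueous KOH.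

Step 7
Reactants: 12 4-hydroxybenzoic acid
Product: 13 4-{[(benzyloxy)carbonyl]oxy}benzoic acid
Conditions: CbzCl (1.1 equiv), aq NaOH (2 equiv), 0 °C; then HCl to pH 2
Reagents that add atoms: benzyl chloroformate, O=C(Cl)OCc1ccccc1
Why: Schotten–Baumann acylation: the phenoxide of the dianion is the better nucleophile toward the chloroformate, and any mixed anhydride formed at the carboxylate is hydrolysed back in the cold aqueous medium, leaving the aryl benzyl carbonate.

Step 8
Reactants: 13 4-{[(benzyloxy)carbonyl]oxy}benzoic acid; 14 Meldrum's acid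
Product: 16 benzyl 4-[(2,2-dimethyl-4,6-dioxo-1,3-dioxan-5-ylidene)(hydroxy)methyl]phenyl carbonate, via acid chloride 15 (not isolated)
Conditions: (COCl)2, DMF (cat.), CH2Cl2, 0 °C → rt; evaporate; 14, pyridine (2.2 equiv), CH2Cl2, 0 °C → rt; wash with 1 M HCl
Reagents that add atoms: none
Why: C-acylation of Meldrum's acid by an acid chloride: the pyridine-generated enolate attacks the acid chloride, which is far more electrophilic than the aryl carbonate, and should give the enolised acyl Meldrum's acid.

Step 9
Reactants: 16 benzyl 4-[(2,2-dimethyl-4,6-dioxo-1,3-dioxan-5-ylidene)(hydroxy)methyl]phenyl carbonate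
Product: 17 tert-butyl 3-(4-{[(benzyloxy)carbonyl]oxy}phenyl)-3-oxopropanoate
Conditions: t-BuOH (5 equiv), toluene, 90 °C
Reagents that add atoms: tert-butanol, CC(C)(C)O
Why: Thermal alcoholysis of an acyl Meldrum's acid: loss of acetone and CO2 gives an acylketene that tert-butanol traps as the β-keto tert-butyl ester under neutral conditions that leave the carbonate intact.

Step 10
Reactants: 17 tert-butyl 3-(4-{[(benzyloxy)carbonyl]oxy}phenyl)-3-oxopropanoate
Product: 18 tert-butyl (3R)-3-(4-{[(benzyloxy)carbonyl]oxy}phenyl)-3-hydroxypropanoate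
Conditions: [RuCl(p-cymene)((S)-BINAP)]Cl (1 mol%), H2 (30 atm), EtOH, 50 °C
Reagents that add atoms: none
Why: Noyori asymmetric hydrogenation of a β-keto ester: the chelated keto ester is reduced from the face selected by (S)-BINAP, the same facial sense that turns acetoacetates into (S)-3-hydroxybutanoates, and the descriptor is R here only because the aryl group outranks CH2CO2tBu; the catalyst does not hydrogenolyse the benzyl carbonate.

Step 11
Reactants: 11 3,5-bis(benzyloxy)-4-[(2R)-1-methylpiperidin-2-yl]phenol; 18 tert-butyl (3R)-3-(4-{[(benzyloxy)carbonyl]oxy}phenyl)-3-hydroxypropanoate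
Product: 19 tert-butyl (3S)-3-{3,5-bis(benzyloxy)-4-[(2R)-1-methylpiperidin-2-yl]phenoxy}-3-(4-{[(benzyloxy)carbonyl]oxy}phenyl)propanoate
Conditions: PPh3 (1.5 equiv), DIAD (1.5 equiv), toluene, 0 °C → rt
Reagents that add atoms: none
Why: Mitsunobu etherification: the phenoxide displaces the alkoxyphosphonium ion of the secondary benzylic alcohol by SN2 with inversion, turning the (R)-carbinol into the (S)-aryl ether; the electron-poor carbonate on ring B disfavours an SN1 path and the tertiary amine has no N–H to compete.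

Step 12
Reactants: 19 tert-butyl (3S)-3-{3,5-bis(benzyloxy)-4-[(2R)-1-methylpiperidin-2-yl]phenoxy}-3-(4-{[(benzyloxy)carbonyl]oxy}phenyl)propanoate
Product: 20 (3S)-3-{3,5-bis(benzyloxy)-4-[(2R)-1-methylpiperidin-2-yl]phenoxy}-3-(4-{[(benzyloxy)carbonyl]oxy}phenyl)propanoic acid
Conditions: TFA/CH2Cl2 (1:4), Et3SiH (2 equiv), 0 °C → rt; evaporate with toluene (acid kept as its trifluoroacetate salt)
Reagents that add atoms: none
Why: Acidolysis of a tert-butyl ester (E1 loss of isobutene from the protonated ester) leaves benzyl ethers and the benzyl carbonate untouched, triethylsilane intercepts stray tert-butyl cation before it can alkylate ring A, and no base is used that could cleave the carbonate or expel the β-aryloxy group.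

Step 13
Reactants: 20 (3S)-3-{3,5-bis(benzyloxy)-4-[(2R)-1-methylpiperidin-2-yl]phenoxy}-3-(4-{[(benzyloxy)carbonyl]oxy}phenyl)propanoic acid
Product: 22 benzyl 4-{(2S)-5,7-bis(benzyloxy)-6-[(2R)-1-methylpiperidin-2-yl]-4-oxo-3,4-dihydro-2H-chromen-2-yl}phenyl carbonate, via mixed trifluoroacetic anhydride 21 (not isolated)
Conditions: TFAA (3 equiv), TFA (5 equiv), CH2Cl2, 0 °C → rt; cold aq NaHCO3
Reagents that add atoms: none
Why: TFAA converts the carboxylic acid of 20 (amine held as its trifluoroacetate salt) into mixed anhydride 21, whose acylium ion (or protonated anhydride) is attacked by the ring A carbon ortho to the ether oxygen, and loss of a proton restores aromaticity and forms the aryl ketone bond C4–C4a. The closest known reaction type is the intramolecular Friedel–Crafts acylation of 3-aryloxypropanoic acids to chroman-4-ones. Ring C closes by attack of the arene on the exocyclic acyl carbon in a six-membered exo mode (6-exo-trig on the anhydride carbonyl), the only ring size the three-atom tether allows. No stereocentre is created: C2 was set by the Mitsunobu inversion and the piperidine carbon by the sulfinamide, and both are carried through. The step needs site selectivity on ring A and chemoselectivity over ionisation at the benzylic ether carbon. The first is secured because the piperidine is para to the ether oxygen, so the two ortho carbons are homotopic and each is activated by the ether oxygen, one ortho benzyloxy and one para benzyloxy group; the second is secured because the carbonate on ring B withholds electron density from C2 and the nitrogen is protonated, so neither the C2–O bond nor the benzylic C–N bond should ionise at 0 °C.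

Step 14
Reactants: 22 benzyl 4-{(2S)-5,7-bis(benzyloxy)-6-[(2R)-1-methylpiperidin-2-yl]-4-oxo-3,4-dihydro-2H-chromen-2-yl}phenyl carbonate
Product: 23 (2S)-5,7-dihydroxy-2-(4-hydroxyphenyl)-6-[(2R)-1-methylpiperidin-2-yl]-2,3-dihydro-4H-chromen-4-one
Conditions: H2 (1 atm), 10% Pd/C, EtOAc/MeOH, rt; stop after uptake of three equivalents
Reagents that add atoms: none
Why: Heterogeneous hydrogenolysis: the two benzyl ethers give toluene and the benzyl carbonate gives toluene and CO2, under neutral conditions that should neither open ring C to a chalcone (so C2 is kept) nor cleave the hindered benzylic C–N bond or reduce the C4 ketone if the reaction is stopped at the calculated uptake.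

**Compound list**

1 | 4-bromo-2,6-difluorobenzaldehyde | O=Cc1c(F)cc(Br)cc1F | starting material
2 | 2,6-bis(benzyloxy)-4-bromobenzaldehyde | O=Cc1c(OCc2ccccc2)cc(Br)cc1OCc1ccccc1 | intermediate
3 | (S)-tert-butanesulfinamide | CC(C)(C)[S@](=O)N | starting material
4 | (S,E)-N-[2,6-bis(benzyloxy)-4-bromobenzylidene]-2-methylpropane-2-sulfinamide | CC(C)(C)[S@](=O)/N=C/c1c(OCc2ccccc2)cc(Br)cc1OCc1ccccc1 | intermediate
5 | 1-bromo-4-chlorobutane | ClCCCCBr | starting material
6 | 4-chlorobutylmagnesium bromide | ClCCCC[Mg]Br | intermediate (not isolated)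
7 | (S)-N-{(1R)-1-[2,6-bis(benzyloxy)-4-bromophenyl]-5-chloropentyl}-2-methylpropane-2-sulfinamide | CC(C)(C)[S@](=O)N[C@H](CCCCCl)c1c(OCc2ccccc2)cc(Br)cc1OCc1ccccc1 | intermediate
8 | (1R)-1-[2,6-bis(benzyloxy)-4-bromophenyl]-5-chloropentan-1-amine (formed as its hydrochloride) | N[C@H](CCCCCl)c1c(OCc2ccccc2)cc(Br)cc1OCc1ccccc1 | intermediate (not isolated)
9 | (2R)-2-[2,6-bis(benzyloxy)-4-bromophenyl]piperidine | N1CCCC[C@@H]1c1c(OCc2ccccc2)cc(Br)cc1OCc1ccccc1 | intermediate
10 | (2R)-2-[2,6-bis(benzyloxy)-4-bromophenyl]-1-methylpiperidine | CN1CCCC[C@@H]1c1c(OCc2ccccc2)cc(Br)cc1OCc1ccccc1 | intermediate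
11 | 3,5-bis(benzyloxy)-4-[(2R)-1-methylpiperidin-2-yl]phenol | CN1CCCC[C@@H]1c1c(OCc2ccccc2)cc(O)cc1OCc1ccccc1 | intermediate
12 | 4-hydroxybenzoic acid | OC(=O)c1ccc(O)cc1 | starting material
13 | 4-{[(benzyloxy)carbonyl]oxy}benzoic acid | OC(=O)c1ccc(OC(=O)OCc2ccccc2)cc1 | intermediate
14 | Meldrum's acid (2,2-dimethyl-1,3-dioxane-4,6-dione) | CC1(C)OC(=O)CC(=O)O1 | starting material
15 | benzyl 4-(chlorocarbonyl)phenyl carbonate | ClC(=O)c1ccc(OC(=O)OCc2ccccc2)cc1 | intermediate (not isolated)
16 | benzyl 4-[(2,2-dimethyl-4,6-dioxo-1,3-dioxan-5-ylidene)(hydroxy)methyl]phenyl carbonate | CC1(C)OC(=O)C(=C(O)c2ccc(OC(=O)OCc3ccccc3)cc2)C(=O)O1 | intermediate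
17 | tert-butyl 3-(4-{[(benzyloxy)carbonyl]oxy}phenyl)-3-oxopropanoate | CC(C)(C)OC(=O)CC(=O)c1ccc(OC(=O)OCc2ccccc2)cc1 | intermediate
18 | tert-butyl (3R)-3-(4-{[(benzyloxy)carbonyl]oxy}phenyl)-3-hydroxypropanoate | CC(C)(C)OC(=O)C[C@@H](O)c1ccc(OC(=O)OCc2ccccc2)cc1 | intermediate
19 | tert-butyl (3S)-3-{3,5-bis(benzyloxy)-4-[(2R)-1-methylpiperidin-2-yl]phenoxy}-3-(4-{[(benzyloxy)carbonyl]oxy}phenyl)propanoate | CN1CCCC[C@@H]1c1c(OCc2ccccc2)cc(O[C@@H](CC(=O)OC(C)(C)C)c2ccc(OC(=O)OCc3ccccc3)cc2)cc1OCc1ccccc1 | intermediate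
20 | (3S)-3-{3,5-bis(benzyloxy)-4-[(2R)-1-methylpiperidin-2-yl]phenoxy}-3-(4-{[(benzyloxy)carbonyl]oxy}phenyl)propanoic acid | CN1CCCC[C@@H]1c1c(OCc2ccccc2)cc(O[C@@H](CC(=O)O)c2ccc(OC(=O)OCc3ccccc3)cc2)cc1OCc1ccccc1 | intermediate (key-step precursor)
21 | mixed anhydride of 20 with trifluoroacetic acid | CN1CCCC[C@@H]1c1c(OCc2ccccc2)cc(O[C@@H](CC(=O)OC(=O)C(F)(F)F)c2ccc(OC(=O)OCc3ccccc3)cc2)cc1OCc1ccccc1 | intermediate (not isolated)
22 | benzyl 4-{(2S)-5,7-bis(benzyloxy)-6-[(2R)-1-methylpiperidin-2-yl]-4-oxo-3,4-dihydro-2H-chromen-2-yl}phenyl carbonate | CN1CCCC[C@@H]1c1c(OCc3ccccc3)cc2c(c1OCc1ccccc1)C(=O)C[C@@H](c1ccc(OC(=O)OCc3ccccc3)cc1)O2 | intermediate (key-step product)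
23 | (2S)-5,7-dihydroxy-2-(4-hydroxyphenyl)-6-[(2R)-1-methylpiperidin-2-yl]-2,3-dihydro-4H-chromen-4-one | CN1CCCC[C@@H]1c1c(O)cc2c(c1O)C(=O)C[C@@H](c1ccc(O)cc1)O2 | target

**Step count**

Total: 14 steps. Longest linear sequence: 10 steps (steps 1–6, then 11–14); the ring B branch (steps 7–10) is 4 steps.

**Steps most likely to fail**

1. Step 13 (key step). The risk is loss of configuration or of material through acid-promoted ionisation at the benzylic ether carbon C2 (racemisation, or elimination to a cinnamic acid with release of the phenol) or at the benzylic C–N bond of the piperidine on the electron-rich ring; intermolecular trifluoroacetylation of ring A may also compete with ring closure.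
Fallback, setting out from phenol 11 and rejoining at target 23, with ring C closed through the O1–C2 bond and C2 set by catalysis instead. C-acetylation of 11 ortho to the hydroxyl group (AcOH, TFAA, CH2Cl2; either ortho carbon is again equivalent) should give 1-{2,4-bis(benzyloxy)-6-hydroxy-3-[(2R)-1-methylpiperidin-2-yl]phenyl}ethan-1-one F1. Condensation with DMF dimethyl acetal (toluene, 90 °C) should give the enaminone (2E)-1-{2,4-bis(benzyloxy)-6-hydroxy-3-[(2R)-1-methylpiperidin-2-yl]phenyl}-3-(dimethylamino)prop-2-en-1-one F2. Treatment with HCl in CH2Cl2 should close it to the chromone 5,7-bis(benzyloxy)-6-[(2R)-1-methylpiperidin-2-yl]-4H-chromen-4-one F3. Enantioselective conjugate addition of 4-(benzyloxy)phenylboronic acid (Pd(OCOCF3)2, t-BuPyOX of the handedness that gives the 2S adduct, NH4PF6, H2O, ClCH2CH2Cl, 60 °C) should give (2S)-5,7-bis(benzyloxy)-2-[4-(benzyloxy)phenyl]-6-[(2R)-1-methylpiperidin-2-yl]-2,3-dihydro-4H-chromen-4-one F4. Hydrogenolysis of F4 (H2, Pd/C) returns to the route at 23.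

2. Step 11 (Mitsunobu). The risk is elimination of the alkoxyphosphonium intermediate through the acidic ester α-protons to the cinnamate, possibly promoted by the basic piperidine, and partial loss of enantiopurity if the displacement is not purely SN2.
Fallback, setting out from phenol 11 and rejoining at acid 20, using a coupling partner without acidic α-protons. 4-Hydroxybenzaldehyde and CbzCl (pyridine, CH2Cl2) should give 4-formylphenyl benzyl carbonate F5. Keck allylation (Ti(OiPr)4, BINOL of the handedness that gives the R carbinol, allyltributylstannane) should give benzyl 4-[(1R)-1-hydroxybut-3-en-1-yl]phenyl carbonate F6. Mitsunobu coupling with 11 (PPh3, DIAD, inversion) should give benzyl 4-[(1S)-1-{3,5-bis(benzyloxy)-4-[(2R)-1-methylpiperidin-2-yl]phenoxy}but-3-en-1-yl]phenyl carbonate F7. Lemieux–Johnson cleavage (OsO4 cat., NaIO4, 2,6-lutidine, dioxane/H2O) should give benzyl 4-[(1S)-1-{3,5-bis(benzyloxy)-4-[(2R)-1-methylpiperidin-2-yl]phenoxy}-3-oxopropyl]phenyl carbonate F8. Pinnick oxidation of F8 (NaClO2, NaH2PO4, 2-methyl-2-butene) returns to the route at 20.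

3. Step 3 (Grignard addition). The risk is poor facial selectivity, because an ortho benzyloxy oxygen can compete with the sulfinyl oxygen for magnesium and open the chair transition state; slow addition to the doubly ortho-substituted imine and Wurtz-type loss of the chloroalkyl Grignard reagent are further risks.
Fallback, setting out from imine 4 and rejoining at piperidine 9, building the ring by allylation and metathesis. Addition of allylmagnesium bromide (CH2Cl2, −78 °C), or a Zn- or In-mediated Barbier allylation whose facial sense can be tuned by the medium, should give (S)-N-{(1R)-1-[2,6-bis(benzyloxy)-4-bromophenyl]but-3-en-1-yl}-2-methylpropane-2-sulfinamide F9. N-Allylation (NaH, allyl bromide, DMF) should give (S)-N-allyl-N-{(1R)-1-[2,6-bis(benzyloxy)-4-bromophenyl]but-3-en-1-yl}-2-methylpropane-2-sulfinamide F10. Ring-closing metathesis with second-generation Grubbs catalyst (CH2Cl2, 40 °C) should give (2R)-2-[2,6-bis(benzyloxy)-4-bromophenyl]-1-[(S)-tert-butylsulfinyl]-1,2,3,6-tetrahydropyridine F11. Diimide reduction (2-nitrobenzenesulfonyl hydrazide, Et3N), which spares the aryl bromide and the benzyl ethers, should give (2R)-2-[2,6-bis(benzyloxy)-4-bromophenyl]-1-[(S)-tert-butylsulfinyl]piperidine F12. Treatment of F12 with HCl in MeOH returns to the route at 9.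

**Further compounds**

F1 | step 13 | 1-{2,4-bis(benzyloxy)-6-hydroxy-3-[(2R)-1-methylpiperidin-2-yl]phenyl}ethan-1-one | CN1CCCC[C@@H]1c1c(OCc2ccccc2)cc(O)c(C(C)=O)c1OCc1ccccc1
F2 | step 13 | (2E)-1-{2,4-bis(benzyloxy)-6-hydroxy-3-[(2R)-1-methylpiperidin-2-yl]phenyl}-3-(dimethylamino)prop-2-en-1-one | CN1CCCC[C@@H]1c1c(OCc2ccccc2)cc(O)c(C(=O)/C=C/N(C)C)c1OCc1ccccc1
F3 | step 13 | 5,7-bis(benzyloxy)-6-[(2R)-1-methylpiperidin-2-yl]-4H-chromen-4-one | CN1CCCC[C@@H]1c1c(OCc2ccccc2)cc2occc(=O)c2c1OCc1ccccc1
F4 | step 13 | (2S)-5,7-bis(benzyloxy)-2-[4-(benzyloxy)phenyl]-6-[(2R)-1-methylpiperidin-2-yl]-2,3-dihydro-4H-chromen-4-one | CN1CCCC[C@@H]1c1c(OCc2ccccc2)cc2c(c1OCc1ccccc1)C(=O)C[C@@H](c1ccc(OCc3ccccc3)cc1)O2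
F5 | step 11 | 4-formylphenyl benzyl carbonate | O=Cc1ccc(OC(=O)OCc2ccccc2)cc1
F6 | step 11 | benzyl 4-[(1R)-1-hydroxybut-3-en-1-yl]phenyl carbonate | C=CC[C@@H](O)c1ccc(OC(=O)OCc2ccccc2)cc1
F7 | step 11 | benzyl 4-[(1S)-1-{3,5-bis(benzyloxy)-4-[(2R)-1-methylpiperidin-2-yl]phenoxy}but-3-en-1-yl]phenyl carbonate | CN1CCCC[C@@H]1c1c(OCc2ccccc2)cc(O[C@@H](CC=C)c2ccc(OC(=O)OCc3ccccc3)cc2)cc1OCc1ccccc1
F8 | step 11 | benzyl 4-[(1S)-1-{3,5-bis(benzyloxy)-4-[(2R)-1-methylpiperidin-2-yl]phenoxy}-3-oxopropyl]phenyl carbonate | CN1CCCC[C@@H]1c1c(OCc2ccccc2)cc(O[C@@H](CC=O)c2ccc(OC(=O)OCc3ccccc3)cc2)cc1OCc1ccccc1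
F9 | step 3 | (S)-N-{(1R)-1-[2,6-bis(benzyloxy)-4-bromophenyl]but-3-en-1-yl}-2-methylpropane-2-sulfinamide | CC(C)(C)[S@](=O)N[C@H](CC=C)c1c(OCc2ccccc2)cc(Br)cc1OCc1ccccc1
F10 | step 3 | (S)-N-allyl-N-{(1R)-1-[2,6-bis(benzyloxy)-4-bromophenyl]but-3-en-1-yl}-2-methylpropane-2-sulfinamide | CC(C)(C)[S@](=O)N(CC=C)[C@H](CC=C)c1c(OCc2ccccc2)cc(Br)cc1OCc1ccccc1
F11 | step 3 | (2R)-2-[2,6-bis(benzyloxy)-4-bromophenyl]-1-[(S)-tert-butylsulfinyl]-1,2,3,6-tetrahydropyridine | CC(C)(C)[S@](=O)N1CC=CC[C@@H]1c1c(OCc2ccccc2)cc(Br)cc1OCc1ccccc1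
F12 | step 3 | (2R)-2-[2,6-bis(benzyloxy)-4-bromophenyl]-1-[(S)-tert-butylsulfinyl]piperidine | CC(C)(C)[S@](=O)N1CCCC[C@@H]1c1c(OCc2ccccc2)cc(Br)cc1OCc1ccccc1
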